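**Strategy.** Everything rests on disconnecting the C1–C16 bond, so that the seven-membered ring C (C1, C16, C13, C12, C11, C9, C10) is closed last by the furan on a ring A epoxide. In one operation the furan α-carbon C16 opens a 1α,2α-epoxide at C1 with inversion; this forms ring C and delivers the feature the step exploits, C16 on C1 trans to the hydroxyl on C2 across the C1–C2 bond. The precursor is a trans-decalin Δ3-18,19-olide carrying the 1α,2α-epoxide, the 7α-acetate and, on C9, a 3-furyl carbinol side chain as its 12R tert-butyldimethylsilyl ether; the furan is attached only after the epoxide has been made.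

Key step: step 24

Remark 1: clerodane numbering is used throughout (ring A = C1–C5, C10; ring B = C5–C10; C11, C12 on C9; furan C13–C16, C16 being the α-carbon next to C13; C17 on C8; C18 on C4; C19 on C5; C20 on C9); β is the face of H-10.

Remark 2: the sense of induction of D-phenylalanine (step 4) and of (−)-MIB (step 22) is assumed by analogy with the methyl-substituted triketone and with aryl transfer to simple aldehydes; the antipodal catalyst would be taken if the sense proved opposite.

Remark 3: the furan is introduced after the epoxide because N-bromosuccinimide would attack a 3-alkylfuran, and C12 is carried as a bulky, Lewis-acid-stable tert-butyldimethylsilyl ether of fixed 12R configuration so that its oxygen is a poor competitor for C1.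

**Route**

Step 1
Reactants: 1 cyclohexane-1,3-dione; 2 pent-1-en-3-one
Product: 3 2-(3-oxopentyl)cyclohexane-1,3-dione
Conditions: Et3N (cat.), aq. THF, rt, 1 in excess
Reagents that add atoms: none
Why: Michael addition of the acidic 1,3-dione to the vinyl ketone; the excess of 1 should hold the reaction at the mono-adduct.

Step 2
Reactants: 3 2-(3-oxopentyl)cyclohexane-1,3-dione
Product: 4 2-(hydroxymethyl)-2-(3-oxopentyl)cyclohexane-1,3-dione
Conditions: 37% aq. CH2O (excess), NaHCO3 (cat.), aq. THF, 0 °C → rt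
Reagents that add atoms: formaldehyde, C=O
Why: Aldol hydroxymethylation of a 2-alkyl-1,3-dione at carbon; the quaternary adduct cannot dehydrate and introduces C19 at the alcohol level.

Step 3
Reactants: 4 2-(hydroxymethyl)-2-(3-oxopentyl)cyclohexane-1,3-dione
Product: 5 2-(3-oxopentyl)-2-[(triisopropylsilyloxy)methyl]cyclohexane-1,3-dione
Conditions: TIPSOTf, 2,6-lutidine, CH2Cl2, −78 °C
Reagents that add atoms: triisopropylsilyl triflate, CC(C)[Si](C(C)C)(C(C)C)OS(=O)(=O)C(F)(F)F
Why: Silyl triflate silylation of the primary alcohol is fast at low temperature with a hindered base and blocks retro-aldol loss of formaldehyde.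

Step 4
Reactants: 5 2-(3-oxopentyl)-2-[(triisopropylsilyloxy)methyl]cyclohexane-1,3-dione
Product: 6 (8aR)-5-methyl-8a-[(triisopropylsilyloxy)methyl]-3,4,8,8a-tetrahydronaphthalene-1,6(2H,7H)-dione
Conditions: D-phenylalanine (1.0 equiv), (1R)-(−)-10-camphorsulfonic acid (0.5 equiv), DMF, 30 → 70 °C
Reagents that add atoms: none
Why: Hajos–Parrish–Eder–Sauer–Wiechert aldol condensation: the amino-acid enamine of the side-chain ketone attacks one of the two enantiotopic ring carbonyls and dehydration gives the C9=C10 enone, which sets C5 (D-amino acid for this series by analogy with the L-amino acid and the antipodal methyl series).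

Step 5
Reactants: 6 bicyclic enedione
Product: 7 C4 ethylene ketal of 6 (C8 enone kept)
Conditions: ethylene glycol, TsOH·H2O (cat.), 4 Å molecular sieves, rt
Reagents that add atoms: ethylene glycol, OCCO
Why: Acid-catalysed ketalisation is chemoselective for the saturated C4 ketone over the less electrophilic conjugated C8 ketone.

Step 6
Reactants: 7 ketal enone
Product: 9 9β-allyl-9α-methyl-trans-decalin-8-one carrying the C4 ethylene ketal and 5α-CH2OTIPS (H-10 β), via lithium enolate 8 (not isolated)
Conditions: Li, NH3(l)/THF, t-BuOH (1.0 equiv), −78 → −33 °C; isoprene; then allyl bromide, −78 °C → rt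
Reagents that add atoms: allyl bromide, C=CCBr
Why: Birch-type reductive alkylation: protonation at C10 gives the trans-fused C8 enolate regiospecifically, and allylation at C9 occurs anti to the axial C5 substituent, which sets C10 (H β) and C9 (allyl β, methyl α).

Step 7
Reactants: 9 allylated ketone
Product: 11 C8 enol triflate (Δ7), via potassium enolate 10 (not isolated)
Conditions: KN(SiMe3)2, THF, −78 °C; then PhNTf2, −78 → 0 °C
Reagents that add atoms: N-phenylbis(trifluoromethanesulfonimide), O=S(=O)(N(c1ccccc1)S(=O)(=O)C(F)(F)F)C(F)(F)F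
Why: Enol triflate formation; the ketone can enolise only toward C7 because C9 is quaternary.

Step 8
Reactants: 11 enol triflate
Product: 13 primary alcohol (C9 side chain CH2CH2OH), via aldehyde 12 (not isolated)
Conditions: O3, CH2Cl2/MeOH, −78 °C (indicator end point); then NaBH4, −78 → 0 °C
Reagents that add atoms: ozone, [O-][O+]=O
Why: Ozonolysis with reductive work-up; the electron-rich terminal alkene is cleaved in preference to the electron-poor enol triflate, which leaves C11–C12 at the alcohol level.

Step 9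
Reactants: 13 primary alcohol
Product: 14 12,19-bis(triisopropylsilyl) ether of the enol triflate
Conditions: TIPSCl, imidazole, DMF, rt
Reagents that add atoms: triisopropylsilyl chloride, CC(C)[Si](Cl)(C(C)C)C(C)C
Why: Standard silylation of an unhindered primary alcohol.

Step 10
Reactants: 14 bis-silyl enol triflate
Product: 15 Δ7 alkene bearing the C8 methyl (C17)
Conditions: Me2CuLi, THF, −20 → 0 °C
Reagents that add atoms: lithium dimethylcuprate, [Li+].C[Cu-]C
Why: Cuprate cross-coupling of a cycloalkenyl triflate replaces the triflate by methyl with the alkene position fixed.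

Step 11
Reactants: 15 Δ7 alkene
Product: 17 7β-alcohol (8β-H and 17α-methyl), via alkylborane 16 (not isolated)
Conditions: BH3·SMe2, THF, 0 °C → rt; then NaOH, H2O2, 0 °C → rt
Reagents that add atoms: hydrogen peroxide, OO
Why: Hydroboration–oxidation: boron goes to the less substituted C7 and hydrogen to C8, syn and from the β face because the α face is screened by the axial C19 and C20 groups, which sets C8 (methyl α, equatorial).

Step 12
Reactants: 17 7β-alcohol
Product: 18 C7 ketone
Conditions: Dess–Martin periodinane, NaHCO3, CH2Cl2, rt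
Reagents that add atoms: none
Why: Dess–Martin oxidation of a secondary alcohol; the C8 methyl is already equatorial, so enolisation cannot erode C8.

Step 13
Reactants: 18 C7 ketone
Product: 19 7α-alcohol (axial)
Conditions: LiBH(s-Bu)3 (L-Selectride), THF, −78 °C; then H2O
Reagents that add atoms: none
Why: Hindered-hydride reduction: the axial α trajectory at C7 is blocked by the syn-axial C19 and C20 groups, so hydride arrives from the equatorial β side and sets C7 (OH α).

Step 14
Reactants: 19 7α-alcohol
Product: 20 7α-acetate (C4 ketal, two silyl ethers)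
Conditions: Ac2O, DMAP, pyridine, 40 °C
Reagents that add atoms: acetic anhydride, CC(=O)OC(C)=O
Why: DMAP-catalysed acylation of a hindered secondary alcohol.

Step 15
Reactants: 20 7α-acetate ketal
Product: 21 7α-acetoxy C4 ketone
Conditions: PPTS, acetone/H2O, 60 °C
Reagents that add atoms: water, O
Why: Mild acid hydrolysis of the dioxolane frees the C4 ketone while the acetate and the primary triisopropylsilyl ethers should survive.

Step 16
Reactants: 21 C4 ketone
Product: 22 Δ2-4-ketone (enone)
Conditions: IBX, DMSO/fluorobenzene, 70 °C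
Reagents that add atoms: none
Why: IBX dehydrogenation of a ketone to the enone can only occur toward C3 because C5 is quaternary.

Step 17
Reactants: 22 enone
Product: 23 dienyl triflate (C4–OTf, Δ1 and Δ3)
Conditions: Tf2O, 2,6-di-tert-butyl-4-methylpyridine, CH2Cl2, 0 °C → rt
Reagents that add atoms: triflic anhydride, O=S(=O)(OS(=O)(=O)C(F)(F)F)C(F)(F)F
Why: O-triflation of the enone and loss of the γ-proton at C1 gives the conjugated dienyl triflate, the only dienol isomer available, without strong base that would touch the acetate.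

Step 18
Reactants: 23 dienyl triflate
Product: 24 12,19-diol dienyl triflate
Conditions: HF·pyridine, pyridine, THF, 0 °C → rt
Reagents that add atoms: none
Why: Fluoride cleavage of both primary silyl ethers; the vinyl triflate and the acetate tolerate acidic HF·pyridine.

Step 19
Reactants: 24 diol dienyl triflate
Product: 25 7α-acetoxy-12-hydroxy-1,3-dien-18,19-olide
Conditions: Pd(PPh3)4 (10 mol%), CO (1 atm), Et3N, LiCl, MeCN, 65 °C
Reagents that add atoms: carbon monoxide, [C-]#[O+]
Why: Carbonylative lactonisation: oxidative addition of the triflate to zerovalent palladium, CO insertion and capture of the acylpalladium by the neighbouring C19 hydroxyl close the five-membered lactone, far faster than any large ring through the C12 hydroxyl.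

Step 20
Reactants: 25 diene lactone
Product: 27 1α,2α-epoxy-12-hydroxy-Δ3-18,19-olide, via bromohydrin 26 (not isolated)
Conditions: NBS, aq. THF, 0 °C, dark; then K2CO3, 0 °C → rt
Reagents that add atoms: water, O
Why: Bromohydrin formation and base closure: the bromonium ion should form on the β face of the distal C1–C2 alkene (the α face is screened by C9 and its axial methyl C20), water opens it anti, and the alkoxide displaces bromide with inversion, so both epoxide C–O bonds end up α.

Step 21
Reactants: 27 hydroxy epoxide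
Product: 28 1α,2α-epoxy-12-aldehyde
Conditions: Dess–Martin periodinane, NaHCO3, CH2Cl2, 0 °C
Reagents that add atoms: none
Why: Dess–Martin oxidation of the primary alcohol under buffered neutral conditions that leave the epoxide untouched.

Step 22
Reactants: 28 epoxy aldehyde; 29 3-bromofuran
Product: 30 (12R)-12-(furan-3-yl)-12-hydroxy epoxy lactone
Conditions: 29, n-BuLi, t-BuOMe, −78 °C; EtZnCl; N,N,N′,N′-tetraethylethylenediamine; (−)-MIB (10 mol%), toluene; then 28, 0 °C
Reagents that add atoms: none
Why: Amino-alcohol-catalysed enantioselective aryl transfer from a mixed aryl(ethyl)zinc to an aldehyde; the zinc reagent does not touch lactone, acetate or epoxide, and the ligand is expected to direct the furyl group to the Si face, setting C12 as R.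

Step 23
Reactants: 30 furyl carbinol
Product: 31 (12R)-12-(tert-butyldimethylsilyloxy) 1α,2α-epoxy-Δ3-18,19-olide (key-step precursor)
Conditions: TBSCl, imidazole, DMAP (cat.), DMF, rt
Reagents that add atoms: tert-butyldimethylsilyl chloride, CC(C)(C)[Si](C)(C)Cl
Why: Silylation of the secondary alcohol under mildly basic conditions free of Lewis acid, so the epoxide is not activated prematurely.

Step 24
Reactants: 31 epoxy silyl ether
Product: 32 pentacyclic 2α-alcohol with ring C closed (C16 β on C1, 12R silyl ether)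
Conditions: BF3·OEt2 (0.5 equiv), CH2Cl2 (high dilution), −78 → −30 °C; Et3N quench
Reagents that add atoms: none
Why: Boron trifluoride coordinates the epoxide oxygen, furan C16 (the α-carbon next to the alkyl group of the 3-alkylfuran) attacks C1 from the β face anti to the breaking C1–O bond, and loss of the C16 proton restores the furan. The closest known reaction type is the furan-terminated, epoxide-initiated cationic cyclisation, an intramolecular Friedel–Crafts alkylation of 3-alkylfurans by epoxides that is known to close six- and seven-membered rings. Ring C (C1–C16–C13–C12–C11–C9–C10) closes in the 7-exo-tet mode. The new stereocentre C1 is set by inversion at the epoxide carbon, so the α-epoxide dictates C16 β and leaves the C2 oxygen α, trans to it. The step needs C1 over C2 and carbon over oxygen attack: C2 is out of reach of the tether (eight-membered ring) and its ionisation is disfavoured by the C4 acyl group, while the C12 oxygen is held back by the bulk and low basicity of its tert-butyldimethylsilyl ether, whose 12R configuration is expected to place it on the outer side of the forming ring.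

Step 25
Reactants: 32 pentacyclic 2α-alcohol
Product: 33 2α-triisopropylsilyl ether
Conditions: TIPSOTf, 2,6-lutidine, CH2Cl2, 0 °C → rt
Reagents that add atoms: triisopropylsilyl triflate, CC(C)[Si](C(C)C)(C(C)C)OS(=O)(=O)C(F)(F)F
Why: Silyl triflate silylation of the secondary C2 alcohol with a group that outlasts the C12 silyl ether.

Step 26
Reactants: 33 bis-silyl ether
Product: 34 12-alcohol (2α-OTIPS kept)
Conditions: HF·pyridine, pyridine, THF, 0 °C
Reagents that add atoms: none
Why: Selective fluoride desilylation; the tert-butyldimethylsilyl ether is cleaved much faster than the triisopropylsilyl ether.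

Step 27
Reactants: 34 12-alcohol
Product: 35 12-ketone (furyl ketone)
Conditions: Dess–Martin periodinane, NaHCO3, CH2Cl2, rt
Reagents that add atoms: none
Why: Dess–Martin oxidation of the furyl carbinol, which erases the auxiliary C12 stereocentre.

Step 28
Reactants: 35 silyl-protected ketone
Product: 36 CNP0182929.1 (target)
Conditions: HF (48% aq.), MeCN, rt
Reagents that add atoms: none
Why: Acidic fluoride desilylation avoids base, which could eliminate the C2 oxygen γ to the unsaturated lactone.

**Compound list**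

1 | cyclohexane-1,3-dione | O=C1CCCC(=O)C1 | starting material
2 | pent-1-en-3-one (ethyl vinyl ketone) | CCC(=O)C=C | starting material
3 | 2-(3-oxopentyl)cyclohexane-1,3-dione | CCC(=O)CCC1C(=O)CCCC1=O | intermediate
4 | 2-(hydroxymethyl)-2-(3-oxopentyl)cyclohexane-1,3-dione | CCC(=O)CCC1(CO)C(=O)CCCC1=O | intermediate
5 | 2-(3-oxopentyl)-2-[(triisopropylsilyloxy)methyl]cyclohexane-1,3-dione | CCC(=O)CCC1(CO[Si](C(C)C)(C(C)C)C(C)C)C(=O)CCCC1=O | intermediate
6 | (8aR)-5-methyl-8a-[(triisopropylsilyloxy)methyl]-3,4,8,8a-tetrahydronaphthalene-1,6(2H,7H)-dione (C4 and C8 ketones, C9=C10, C19 silyl ether α) | CC(C)[Si](C(C)C)(C(C)C)OC[C@]12C(=O)CCCC1=C(C)C(=O)CC2 | intermediate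
7 | C4 ethylene ketal of 6 | CC(C)[Si](C(C)C)(C(C)C)OC[C@]12C3(OCCO3)CCCC1=C(C)C(=O)CC2 | intermediate
8 | lithium C8 enolate (Δ8) of the trans-fused decalin, H-10 β | CC(C)[Si](C(C)C)(C(C)C)OC[C@]12C3(OCCO3)CCC[C@@H]1C(C)=C([O-])CC2.[Li+] | intermediate (not isolated)
9 | 9β-allyl-9α-methyl-trans-decalin-8-one with C4 ethylene ketal and 5α-CH2OTIPS, H-10 β | CC(C)[Si](C(C)C)(C(C)C)OC[C@]12C3(OCCO3)CCC[C@@H]1[C@@](C)(CC=C)C(=O)CC2 | intermediate
10 | potassium Δ7 enolate of 9 | CC(C)[Si](C(C)C)(C(C)C)OC[C@]12C3(OCCO3)CCC[C@@H]1[C@@](C)(CC=C)C([O-])=CC2.[K+] | intermediate (not isolated)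
11 | C8 enol triflate (Δ7) of 9 | CC(C)[Si](C(C)C)(C(C)C)OC[C@]12C3(OCCO3)CCC[C@@H]1[C@@](C)(CC=C)C(OS(=O)(=O)C(F)(F)F)=CC2 | intermediate
12 | C12 aldehyde (C9 side chain CH2CHO) of the enol triflate | CC(C)[Si](C(C)C)(C(C)C)OC[C@]12C3(OCCO3)CCC[C@@H]1[C@@](C)(CC=O)C(OS(=O)(=O)C(F)(F)F)=CC2 | intermediate (not isolated)
13 | C12 alcohol (C9 side chain CH2CH2OH) of the enol triflate | CC(C)[Si](C(C)C)(C(C)C)OC[C@]12C3(OCCO3)CCC[C@@H]1[C@@](C)(CCO)C(OS(=O)(=O)C(F)(F)F)=CC2 | intermediate
14 | 12,19-bis(triisopropylsilyl) ether of the enol triflate | CC(C)[Si](C(C)C)(C(C)C)OC[C@]12C3(OCCO3)CCC[C@@H]1[C@@](C)(CCO[Si](C(C)C)(C(C)C)C(C)C)C(OS(=O)(=O)C(F)(F)F)=CC2 | intermediate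
15 | Δ7 alkene with C8 methyl (C17), C4 ketal, 12,19-bis(silyl ether) | CC(C)[Si](C(C)C)(C(C)C)OC[C@]12C3(OCCO3)CCC[C@@H]1[C@@](C)(CCO[Si](C(C)C)(C(C)C)C(C)C)C(C)=CC2 | intermediate
16 | 7β-boryl adduct (8β-H, 17α-methyl) | CC(C)[Si](C(C)C)(C(C)C)OC[C@]12C3(OCCO3)CCC[C@@H]1[C@@](C)(CCO[Si](C(C)C)(C(C)C)C(C)C)[C@H](C)[C@@H](B)C2 | intermediate (not isolated)
17 | 7β-alcohol (8β-H, 17α-methyl) | CC(C)[Si](C(C)C)(C(C)C)OC[C@]12C3(OCCO3)CCC[C@@H]1[C@@](C)(CCO[Si](C(C)C)(C(C)C)C(C)C)[C@H](C)[C@@H](O)C2 | intermediate
18 | C7 ketone (17α-methyl) | CC(C)[Si](C(C)C)(C(C)C)OC[C@]12C3(OCCO3)CCC[C@@H]1[C@@](C)(CCO[Si](C(C)C)(C(C)C)C(C)C)[C@H](C)C(=O)C2 | intermediate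
19 | 7α-alcohol (axial) | CC(C)[Si](C(C)C)(C(C)C)OC[C@]12C3(OCCO3)CCC[C@@H]1[C@@](C)(CCO[Si](C(C)C)(C(C)C)C(C)C)[C@H](C)[C@H](O)C2 | intermediate
20 | 7α-acetate with C4 ketal | CC(C)[Si](C(C)C)(C(C)C)OC[C@]12C3(OCCO3)CCC[C@@H]1[C@@](C)(CCO[Si](C(C)C)(C(C)C)C(C)C)[C@H](C)[C@H](OC(C)=O)C2 | intermediate
21 | 7α-acetoxy C4 ketone | CC(C)[Si](C(C)C)(C(C)C)OC[C@]12C(=O)CCC[C@@H]1[C@@](C)(CCO[Si](C(C)C)(C(C)C)C(C)C)[C@H](C)[C@H](OC(C)=O)C2 | intermediate
22 | 7α-acetoxy Δ2-4-ketone | CC(C)[Si](C(C)C)(C(C)C)OC[C@]12C(=O)C=CC[C@@H]1[C@@](C)(CCO[Si](C(C)C)(C(C)C)C(C)C)[C@H](C)[C@H](OC(C)=O)C2 | intermediate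
23 | 7α-acetoxy dienyl triflate (C4–OTf, Δ1, Δ3) | CC(C)[Si](C(C)C)(C(C)C)OC[C@]12C(OS(=O)(=O)C(F)(F)F)=CC=C[C@@H]1[C@@](C)(CCO[Si](C(C)C)(C(C)C)C(C)C)[C@H](C)[C@H](OC(C)=O)C2 | intermediate
24 | 12,19-diol dienyl triflate | OC[C@]12C(OS(=O)(=O)C(F)(F)F)=CC=C[C@@H]1[C@@](C)(CCO)[C@H](C)[C@H](OC(C)=O)C2 | intermediate
25 | 7α-acetoxy-12-hydroxy-1,3-dien-18,19-olide | CC(=O)O[C@@H]1C[C@@]23COC(=O)C2=CC=C[C@@H]3[C@@](C)(CCO)[C@@H]1C | intermediate
26 | 1β-bromo-2α-hydroxy-Δ3-18,19-olide (bromohydrin) | CC(=O)O[C@@H]1C[C@@]23COC(=O)C2=C[C@H](O)[C@@H](Br)[C@@H]3[C@@](C)(CCO)[C@@H]1C | intermediate (not isolated)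
27 | 1α,2α-epoxy-12-hydroxy-Δ3-18,19-olide | CC(=O)O[C@@H]1C[C@@]23COC(=O)C2=C[C@@H]2O[C@@H]2[C@@H]3[C@@](C)(CCO)[C@@H]1C | intermediate
28 | 1α,2α-epoxy-12-oxo (aldehyde) Δ3-18,19-olide | CC(=O)O[C@@H]1C[C@@]23COC(=O)C2=C[C@@H]2O[C@@H]2[C@@H]3[C@@](C)(CC=O)[C@@H]1C | intermediate
29 | 3-bromofuran | Brc1ccoc1 | starting material
30 | (12R)-12-(furan-3-yl)-12-hydroxy 1α,2α-epoxy-Δ3-18,19-olide | CC(=O)O[C@@H]1C[C@@]23COC(=O)C2=C[C@@H]2O[C@@H]2[C@@H]3[C@@](C)(C[C@@H](O)c2ccoc2)[C@@H]1C | intermediate
31 | (12R)-12-(tert-butyldimethylsilyloxy) 1α,2α-epoxy-Δ3-18,19-olide with 3-furyl side chain (key-step precursor) | CC(=O)O[C@@H]1C[C@@]23COC(=O)C2=C[C@@H]2O[C@@H]2[C@@H]3[C@@](C)(C[C@@H](O[Si](C)(C)C(C)(C)C)c2ccoc2)[C@@H]1C | intermediate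
32 | pentacyclic 2α-alcohol with C1–C16 bond (C16 β) and 12R silyl ether (key-step product) | CC(=O)O[C@@H]1C[C@@]23COC(=O)C2=C[C@H](O)[C@H]2c4occc4[C@H](O[Si](C)(C)C(C)(C)C)C[C@@](C)([C@@H]1C)[C@@H]23 | intermediate
33 | 2α-triisopropylsilyl ether of 32 | CC(=O)O[C@@H]1C[C@@]23COC(=O)C2=C[C@H](O[Si](C(C)C)(C(C)C)C(C)C)[C@H]2c4occc4[C@H](O[Si](C)(C)C(C)(C)C)C[C@@](C)([C@@H]1C)[C@@H]23 | intermediate
34 | 12-alcohol with 2α-triisopropylsilyl ether | CC(=O)O[C@@H]1C[C@@]23COC(=O)C2=C[C@H](O[Si](C(C)C)(C(C)C)C(C)C)[C@H]2c4occc4[C@H](O)C[C@@](C)([C@@H]1C)[C@@H]23 | intermediate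
35 | 12-ketone with 2α-triisopropylsilyl ether | CC(=O)O[C@@H]1C[C@@]23COC(=O)C2=C[C@H](O[Si](C(C)C)(C(C)C)C(C)C)[C@H]2c4occc4C(=O)C[C@@](C)([C@@H]1C)[C@@H]23 | intermediate
36 | CNP0182929.1: 7α-acetoxy-2α-hydroxy-12-oxo-Δ3-18,19-olide with furan C16 bonded to C1 (β) | CC(=O)O[C@@H]1C[C@@]23COC(=O)C2=C[C@H](O)[C@H]2c4occc4C(=O)C[C@@](C)([C@@H]1C)[C@@H]23 | target

**Count and risks**

Total step count: 28. Longest linear sequence: 28 steps (1 → 36); 3-bromofuran 29 enters at step 22.

Steps most likely to fail:

Step 24. What may go wrong: capture of the activated C1 by the C12 ether oxygen or by fluoride before the slower seven-membered closure, or acid-induced degradation of the furan. The fallback raises the carbon nucleophilicity at C16 by ipso-substitution of a furylsilane. It sets out from epoxy aldehyde 28 and 3-bromofuran 29. Compound 29 would be silylated at C2 (LiN(i-Pr)2, Me3SiCl, THF, −78 °C) to 3-bromo-2-(trimethylsilyl)furan F1. Its ethylzinc reagent (n-BuLi, EtZnCl) would be added to 28 under the (−)-MIB conditions of step 22 to give the 12R carbinol F2, which would be silylated (TBSCl, imidazole) to the bis-silyl precursor F3. A Lewis acid without transferable halide (Sc(OTf)3, CH2Cl2, −40 °C) should then close ring C by attack of the silicon-bearing C16 on C1 with loss of the trimethylsilyl group, and the route is rejoined at 32.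

Step 20. What may go wrong: formation of the bromonium ion on the α rather than the β face, which after closure would lead to the β-epoxide. Direct oxygen transfer is then the answer, because it places oxygen on the face that the electrophile prefers. Diene 25 would be treated with dimethyldioxirane (acetone, −20 °C) to give 27 directly, where the route is rejoined; this fallback makes no new compound (F0).

Step 4. What may go wrong: slow or poorly enantioselective aldol cyclisation because the bulky silyloxymethyl group sits next to both ring carbonyls. The angular carbon would then be brought in as an allyl group, a substituent that this cyclisation is known to accept, and cut down to C19 afterwards. The fallback sets out from 1. C-allylation (allyl bromide, aq. KOH, Cu powder) would give 2-allylcyclohexane-1,3-dione F4, and Michael addition to 2 the triketone F5. The D-phenylalanine/camphorsulfonic acid cyclisation would give the (8aS)-8a-allyl enedione F6, and ketalisation as in step 5 its C4 ketal F7. RuHCl(CO)(PPh3)3 (toluene, 80 °C) would shift the alkene to the (E)-propenyl compound F8. Ozonolysis (CH2Cl2/MeOH, −78 °C) would give the angular aldehyde F9, reduced in the same flask (NaBH4, −78 °C) to the angular alcohol F10. Silylation (TIPSCl, imidazole) returns to 7.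

Further compounds

F1 | step 24 | 3-bromo-2-(trimethylsilyl)furan | C[Si](C)(C)c1occc1Br
F2 | step 24 | (12R)-12-hydroxy-12-[2-(trimethylsilyl)furan-3-yl] 1α,2α-epoxy-Δ3-18,19-olide | CC(=O)O[C@@H]1C[C@@]23COC(=O)C2=C[C@@H]2O[C@@H]2[C@@H]3[C@@](C)(C[C@@H](O)c2ccoc2[Si](C)(C)C)[C@@H]1C
F3 | step 24 | (12R)-12-(tert-butyldimethylsilyloxy)-12-[2-(trimethylsilyl)furan-3-yl] 1α,2α-epoxy-Δ3-18,19-olide | CC(=O)O[C@@H]1C[C@@]23COC(=O)C2=C[C@@H]2O[C@@H]2[C@@H]3[C@@](C)(C[C@@H](O[Si](C)(C)C(C)(C)C)c2ccoc2[Si](C)(C)C)[C@@H]1C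
F0 | step 20 | none | none
F4 | step 4 | 2-allylcyclohexane-1,3-dione | C=CCC1C(=O)CCCC1=O
F5 | step 4 | 2-allyl-2-(3-oxopentyl)cyclohexane-1,3-dione | CCC(=O)CCC1(CC=C)C(=O)CCCC1=O
F6 | step 4 | (8aS)-8a-allyl-5-methyl-3,4,8,8a-tetrahydronaphthalene-1,6(2H,7H)-dione | C=CC[C@]12C(=O)CCCC1=C(C)C(=O)CC2
F7 | step 4 | C4 ethylene ketal of F6 | C=CC[C@]12C3(OCCO3)CCCC1=C(C)C(=O)CC2
F8 | step 4 | angular (E)-prop-1-enyl ketal enone | C/C=C/[C@]12C3(OCCO3)CCCC1=C(C)C(=O)CC2
F9 | step 4 | angular aldehyde ketal enone (not isolated) | O=C[C@]12C3(OCCO3)CCCC1=C(C)C(=O)CC2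
F10 | step 4 | angular hydroxymethyl ketal enone | OC[C@]12C3(OCCO3)CCCC1=C(C)C(=O)CC2
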